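The numbers were set for the occasion; what happens was integrated by code.

Half of the second catalyst sits in the catalyst intermediate once binding has equilibrated at [open intermediate] = 0.125 M, so we reckon where each flask stands against that mark.

    substrate + free catalyst ⇌ free catalyst + open intermediate (K1 = 1.0, k1 = 26.8 /M/s)
    second catalyst + open intermediate ⇌ catalyst intermediate (K2 = 7.98 /M, k2 = 2070 /M/s)
    partner + catalyst intermediate → second catalyst + target (k3 = 49.9 /M/s)
    solid reagent ⇌ partner, rate k4*(cs4 - [partner]) while solid is left; crystals form when [partner] > cs4 (cs4 = 32 mM, k4 = 0.0187 /s)
    open intermediate → decomposed reagent (k5 = 0.00932 /s)

common to all: solid reagent 0.0900 M; free catalyst 0.90 mM; second catalyst 0.45 mM; time 1.0 min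
- west: substrate 0.10 M
- north: substrate 0.15 M
- south-west: substrate 0.20 M
- south-east: substrate 0.30 M
- north-west: substrate 0.50 M

- [target] at the end for west, north, south-west, south-east, north-west, in this order
- the course of these numbers from the first flask to the last (falls, then rises / rises all the way / hardly changes / falls all the way / rises, then falls)

- We start with the opening step alone. The free catalyst is given back unchanged, so the step is pseudo-first-order with 0.0241 /s each way, and with 1.0 it carries [open intermediate] towards [substrate].
- Next we add the decomposition at 0.00932 /s. This gives a linear two-pool system with a slow root 0.00421 /s and a fast root 0.0533 /s. The fraction of the charge standing as open intermediate at 1.0 min is then 36.1%. The charge does not enter this fraction, so we use it for every flask, ignoring the small draw towards target.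
- Now we add binding. The catalyst intermediate falls back at 259 /s, and it goes on at 1.60 /s even with partner at solubility, so falling back is much faster and we treat the binding as an equilibrium.
- This gives the free share φ, the fraction of the second catalyst left unbound, which is the reciprocal of one plus the binding constant times [open intermediate]. For west, φ = 77.6%, and for north-west, φ = 41.0%.
- Last come the partner and the final step. The bound share turns partner over with a pseudo-first-order constant κ, which is k₃ times the second catalyst charged times one minus φ. That gives 0.00502 /s in west and 0.0133 /s in north-west, the latter still slower than dissolution.
- Holding κ at these values for the whole minute, we let [partner] relax at the sum of κ and the dissolution coefficient, and integrating κ[partner] over the minute gives 0.00355 M of target in west. The same integral gives 0.00827 M in north-west.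
- Since κ is larger in north-west than in west, we expect that our row rises all the way, with north-west above west, by a factor of 2.33 for a charge ratio of 5.00.
- The forecast gives 0.0031 M, 0.0041 M, 0.0048 M, 0.0059 M and 0.0072 M, a course that rises all the way, with its reckoning giving “a few mM of target in every flask”.
- The simulation gives 0.00323 M, 0.00429 M, 0.00513 M, 0.00638 M and 0.00792 M, a course that rises all the way, and our value for west lies above its reading. In north-west, the second catalyst left free at the end stood at 41.7% of its charge, against our φ of 41.0%. For south-east, charged at 0.30 M, φ reckons to 53.6%, and the second catalyst left free there stood at 54.6% after 1.00 min.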